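The ratio to carry through these flasks is the time left after the last reading over the lifetime of the target in its falling tail. You get it by climbing a ladder of time scales.

in all of them: starting material 10 mM
- eta: first nucleophile 13 mM; second nucleophile 10 mM; capture agent 0.20 mM; run made earlier
- delta: first nucleophile 17 mM; second nucleophile 10 mM; capture agent 0.20 mM; run made earlier
- larch: first nucleophile 11.0 mM; second nucleophile 10.0 mM; capture agent 0.200 mM; time 20 min
- oak: first nucleophile 14.0 mM; second nucleophile 10.0 mM; capture agent 0.200 mM; time 20 min

| run | time / min | target / % |
|---|---|---|
| eta | 0.833 | 11.5 |
| eta | 2.50 | 20.5 |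
| eta | 5.00 | 21.3 |
| eta | 8.00 | 17.3 |
| eta | 10.0 | 14.1 |
| delta | 0.833 | 12.8 |
| delta | 2.50 | 24.4 |
| delta | 5.00 | 25.1 |
| delta | 8.00 | 20.2 |
| delta | 10.0 | 16.9 |

(readings scatter by 0.5 percentage points)

* which of the two there is more of at the end, larch (solvolysis product / target)
* which of the two there is more of at the end, oak (solvolysis product / target)
* amount of target at the end, in percent of the starting material charged, larch
* amount of target at the end, in percent of the starting material charged, oak

- the analysis behind the earlier runs scatters by 0.5 percentage points, standard deviation
- a reading or a percentage of target counts all its forms, free or not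

On the fastest rung the target is being built, and you see it reach its top reading near 5.00 min, at 21.3% in eta and 25.1% in delta. That top grows by a factor 1.18 for a factor 1.31 in first nucleophile, so my reckoning is that a path without first nucleophile takes a share, and I expect solvolysis product above target in larch and oak.

On the next rung the flask shows only a net fall, and I treat it as a pseudo-first-order decay. The last two readings give 0.102 min⁻¹ in eta and 0.0892 min⁻¹ in delta. Each reading scatters by 0.5 percentage points, so I take the mean, 0.0957 min⁻¹, a lifetime of about 10.4 min, longer than the climb.

The slowest rung is the wait from 10.0 min to 20 min, which is 0.957 tail lifetimes, so if the rate holds a flask keeps 38.4% of its last reading. A straight line in first nucleophile through the readings at 10.0 min gives 12.7% for larch, an extrapolation below the 13 mM of eta, and 14.8% for oak, an interpolation between eta and delta, so I commit to 4.88% for larch and 5.68% for oak.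

The forecast names solvolysis product for both flasks and gives 6% (4% to 8%) for larch and 7% (4.8% to 9.2%) for oak, above my figures, on the ground that “Extrapolating from 10 to 20 min, decay continues at about 0.09/min”.

Larch ends at 4.76% target against 44.5% solvolysis product, and oak at 5.94% against 40.3%.

    starting material → open intermediate (k = 0.00723 s⁻¹)
    first nucleophile + open intermediate → target (k = 159 M⁻¹ s⁻¹)
    second nucleophile + open intermediate → other capture product (k = 99.9 M⁻¹ s⁻¹)
    open intermediate → solvolysis product (k = 1.84 s⁻¹)
    crystals ⇌ target, rate k5*(cs5 - [target]) while solid is left; crystals form when [target] > cs5 (solubility = 4.00 mM, k = 0.122 s⁻¹)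
    second nucleophile + target → over-reaction product (k = 0.323 M⁻¹ s⁻¹)
    open intermediate + capture agent → trapped intermediate (k = 0.0389 M⁻¹ s⁻¹)

Between 10.0 min and 20.0 min larch's target falls from 12.7% to 4.76% while its over-reaction product climbs from 22.0% to 30.4%. The count of 0.957 tail lifetimes applied to that 12.7% gives 4.88% for larch. For the flask like larch but with 19 mM of first nucleophile, extending the same line in first nucleophile and applying the same count gives 7.03%, and that flask stands at 7.67%.

(The runs were computed for an exercise, noise included.)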